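**Plan**
- Retrosynthesis: the depside ester bond C(=O)–O4' and the 2'-O–CH3 bond are cut first, leaving a 2-O-benzyl ring-A acid and benzyl 2,4-dihydroxy-6-propylbenzoate. The latter is traced back to a cyclohexane-1,3-dione, which is cut at C1'–C6' and C2'–C3'.
- Enabling feature: in ring B the carboxyl-bearing C1' sits between oxygenated C2' and propyl-bearing C6', and the second oxygen is on C4'. C1', C2' and the carboxyl carbon are therefore a malonate, and C3'–C6' with the propyl chain are hept-3-en-2-one.
- Forward: ring B is closed first as a saturated six-membered carbocycle by Michael–Dieckmann annulation and then dehydrogenated to the resorcinol ester. Ring A is bought as olivetol and gains its carboxyl carbon by formylation and oxidation.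
- Joining: 4'-O-acylation by the ring-A acid, then 2'-O-methylation, then hydrogenolysis of both benzyl groups.
- Stereochemistry: the target has no stereocentre. The two sp3 centres of the dione form racemic and disappear on aromatisation.

Key step: step 1

Assumption: the annulation product is drawn as its diketo, trans form, although it should exist largely as an enol. Ring-A positions carry plain numbers and ring-B positions primed numbers.

**Route**

Step 1
Reactants: 1 dibenzyl malonate; 2 (E)-hept-3-en-2-one
Product: 5 benzyl 2,4-dioxo-6-propylcyclohexane-1-carboxylate (racemic trans), via Michael adduct 3 (not isolated), via sodium enolate 4 (not isolated)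
Conditions: NaH (1.1 equiv), BnOH (1.2 equiv), toluene, 0 °C to rt; add 1, then 2; 80 °C; cold 1 M HCl
Reagents that add atoms: none
Why: Sodium benzyloxide deprotonates 1, and the malonate anion adds to the β-carbon of 2 in a Michael addition (C1'–C6' bond, adduct 3); the ketone then enolises toward its methyl group and this carbon attacks one benzyl ester in a Dieckmann (intramolecular Claisen) condensation (C2'–C3' bond), expelling benzyl alcohol. The closest known reaction type is the malonate–enone Michael–Dieckmann annulation that gives alkyl 6-alkyl-2,4-dioxocyclohexanecarboxylates. The ring closes in a 6-exo-trig acyl substitution, whereas the enolate on the other side of the ketone could only form a four-membered ring, so ring size alone fixes the regiochemistry. C1' and C6' are formed racemic; C1' lies between two carbonyls and equilibrates, so the ester and the propyl group should settle trans (both equatorial), and both centres are erased in step 2. The step needs 1,4- over 1,2-addition and ring closure over retro-Michael cleavage; the soft stabilised nucleophile secures the first and the irreversible formation of the cyclic β-diketone enolate 4 the second, while pairing benzyloxide with benzyl esters makes transesterification degenerate.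

Step 2
Reactants: 5 benzyl 2,4-dioxo-6-propylcyclohexane-1-carboxylate
Product: 7 benzyl 2,4-dihydroxy-6-propylbenzoate, via bromo dione 6 (not isolated)
Conditions: Br2 (1.0 equiv), DMF, 0 °C; then 60–80 °C
Reagents that add atoms: none
Why: Bromination of the enol at C3' followed by loss of HBr and tautomerisation (halogenation–dehydrohalogenation aromatisation of a cyclohexane-1,3-dione) should give the resorcinol ester, with a single equivalent of bromine limiting bromination of the aromatic product.

Step 3
Reactants: 8 olivetol
Product: 10 2,4-dihydroxy-6-pentylbenzaldehyde, via iminium chloride 9 (not isolated)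
Conditions: POCl3, DMF, 0 °C to rt; then H2O, 50 °C
Reagents that add atoms: N,N-dimethylformamide CN(C)C=O; water O
Why: In this Vilsmeier–Haack formylation the chloroiminium ion attacks the ring position para to one hydroxyl and ortho to the other, as in resorcinol itself, and hydrolysis of iminium 9 releases the aldehyde.

Step 4
Reactants: 10 2,4-dihydroxy-6-pentylbenzaldehyde
Product: 11 2-hydroxy-4-methoxy-6-pentylbenzaldehyde
Conditions: MeI (1.05 equiv), K2CO3 (1.0 equiv), acetone, rt to 40 °C
Reagents that add atoms: iodomethane CI
Why: In this Williamson etherification the 2-hydroxyl is held in a hydrogen bond to the aldehyde and is the poorer nucleophile, so one equivalent of iodomethane should alkylate the free 4-hydroxyl.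

Step 5
Reactants: 11 2-hydroxy-4-methoxy-6-pentylbenzaldehyde
Product: 12 2-(benzyloxy)-4-methoxy-6-pentylbenzaldehyde
Conditions: BnBr, K2CO3, DMF, 60 °C
Reagents that add atoms: benzyl bromide BrCc1ccccc1
Why: Williamson benzylation under more forcing conditions (excess reagent, DMF, heat) alkylates the remaining chelated hydroxyl, which must be masked so that ring A cannot acylate itself in step 7.

Step 6
Reactants: 12 2-(benzyloxy)-4-methoxy-6-pentylbenzaldehyde
Product: 13 2-(benzyloxy)-4-methoxy-6-pentylbenzoic acid
Conditions: NaClO2, NaH2PO4, 2-methyl-2-butene, t-BuOH/THF/H2O, rt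
Reagents that add atoms: sodium chlorite [Na+].[O-]Cl=O
Why: The Pinnick (Lindgren) oxidation converts the hindered aryl aldehyde into the acid under buffered conditions that leave the benzyl ether alone, while the alkene scavenges hypochlorous acid and so protects the electron-rich ring from chlorination.

Step 7
Reactants: 13 2-(benzyloxy)-4-methoxy-6-pentylbenzoic acid; 7 benzyl 2,4-dihydroxy-6-propylbenzoate
Product: 15 benzyl 4-{[2-(benzyloxy)-4-methoxy-6-pentylbenzoyl]oxy}-2-hydroxy-6-propylbenzoate, via mixed anhydride 14 (not isolated)
Conditions: (CF3CO)2O, toluene, rt; aq. NaHCO3 work-up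
Reagents that add atoms: none
Why: In this mixed-anhydride esterification the electron-rich, doubly ortho-substituted aroyl trifluoroacetate 14 acts as an acylium-type donor and should acylate the free 4'-hydroxyl, because the 2'-hydroxyl is hydrogen-bonded to and crowded by the neighbouring benzyl ester.

Step 8
Reactants: 15 benzyl 4-{[2-(benzyloxy)-4-methoxy-6-pentylbenzoyl]oxy}-2-hydroxy-6-propylbenzoate
Product: 16 benzyl 4-{[2-(benzyloxy)-4-methoxy-6-pentylbenzoyl]oxy}-2-methoxy-6-propylbenzoate
Conditions: MeI, K2CO3, dry DMF, rt
Reagents that add atoms: iodomethane CI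
Why: Williamson O-methylation of the only remaining phenol should proceed under anhydrous carbonate, since the depside carbonyl is shielded by the two ortho substituents of ring A.

Step 9
Reactants: 16 benzyl 4-{[2-(benzyloxy)-4-methoxy-6-pentylbenzoyl]oxy}-2-methoxy-6-propylbenzoate
Product: 17 4-[(2-hydroxy-4-methoxy-6-pentylbenzoyl)oxy]-2-methoxy-6-propylbenzoic acid (CNP0509830.0)
Conditions: H2 (1 atm), 10% Pd/C, EtOAc, rt
Reagents that add atoms: none
Why: Catalytic hydrogenolysis cleaves the benzylic C–O bonds of the benzyl ether and the benzyl ester in one operation, leaving the aryl ester, the methyl ethers and both rings untouched.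

**Compound list**
1 | dibenzyl malonate | O=C(CC(=O)OCc1ccccc1)OCc1ccccc1 | starting material
2 | (E)-hept-3-en-2-one | CCC/C=C/C(C)=O | starting material
3 | dibenzyl 2-(2-oxoheptan-4-yl)propanedioate (racemic Michael adduct; not isolated) | CCCC(CC(C)=O)C(C(=O)OCc1ccccc1)C(=O)OCc1ccccc1 | intermediate
4 | sodium 6-[(benzyloxy)carbonyl]-3-oxo-5-propylcyclohex-1-en-1-olate (racemic trans; not isolated) | CCC[C@@H]1CC(=O)C=C([O-])[C@H]1C(=O)OCc1ccccc1.[Na+] | intermediate
5 | benzyl 2,4-dioxo-6-propylcyclohexane-1-carboxylate (racemic; trans isomer drawn) | CCC[C@@H]1CC(=O)CC(=O)[C@H]1C(=O)OCc1ccccc1 | intermediate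
6 | benzyl 3-bromo-2,4-dioxo-6-propylcyclohexane-1-carboxylate (stereoisomer mixture; not isolated) | CCCC1CC(=O)C(Br)C(=O)C1C(=O)OCc1ccccc1 | intermediate
7 | benzyl 2,4-dihydroxy-6-propylbenzoate | CCCc1cc(O)cc(O)c1C(=O)OCc1ccccc1 | intermediate
8 | olivetol (5-pentylbenzene-1,3-diol) | CCCCCc1cc(O)cc(O)c1 | starting material
9 | [(2,4-dihydroxy-6-pentylphenyl)methylidene]dimethyliminium chloride (not isolated) | CCCCCc1cc(O)cc(O)c1C=[N+](C)C.[Cl-] | intermediate
10 | 2,4-dihydroxy-6-pentylbenzaldehyde | CCCCCc1cc(O)cc(O)c1C=O | intermediate
11 | 2-hydroxy-4-methoxy-6-pentylbenzaldehyde | CCCCCc1cc(OC)cc(O)c1C=O | intermediate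
12 | 2-(benzyloxy)-4-methoxy-6-pentylbenzaldehyde | CCCCCc1cc(OC)cc(OCc2ccccc2)c1C=O | intermediate
13 | 2-(benzyloxy)-4-methoxy-6-pentylbenzoic acid | CCCCCc1cc(OC)cc(OCc2ccccc2)c1C(=O)O | intermediate
14 | 2-(benzyloxy)-4-methoxy-6-pentylbenzoic trifluoroacetic anhydride (not isolated) | CCCCCc1cc(OC)cc(OCc2ccccc2)c1C(=O)OC(=O)C(F)(F)F | intermediate
15 | benzyl 4-{[2-(benzyloxy)-4-methoxy-6-pentylbenzoyl]oxy}-2-hydroxy-6-propylbenzoate | CCCCCc1cc(OC)cc(OCc2ccccc2)c1C(=O)Oc1cc(CCC)c(C(=O)OCc2ccccc2)c(O)c1 | intermediate
16 | benzyl 4-{[2-(benzyloxy)-4-methoxy-6-pentylbenzoyl]oxy}-2-methoxy-6-propylbenzoate | CCCCCc1cc(OC)cc(OCc2ccccc2)c1C(=O)Oc1cc(CCC)c(C(=O)OCc2ccccc2)c(OC)c1 | intermediate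
17 | 4-[(2-hydroxy-4-methoxy-6-pentylbenzoyl)oxy]-2-methoxy-6-propylbenzoic acid | CCCCCc1cc(OC)cc(O)c1C(=O)Oc1cc(CCC)c(C(=O)O)c(OC)c1 | target

**Step count**
Total: 9 steps. Longest linear sequence: 7 steps (steps 3–9, from olivetol 8). The ring-B branch (steps 1 and 2) joins at step 7.

**Steps most likely to fail**

1. Step 2 (aromatisation). The resorcinol ring may be brominated further once it has formed. The benzyl ester may also be cleaved by HBr and bromide in warm DMF, after which the free acid would decarboxylate. Fallback, setting out from 5: exhaustive bromination with Br2 (3 equiv) and NaOAc in acetic acid at rt should give benzyl 3,5-dibromo-2,4-dihydroxy-6-propylbenzoate F1, which is the deliberate end point of over-bromination. Hydrogenolysis (H2, 10% Pd/C, NaOAc, MeOH, rt) should then remove both bromines together with the benzyl group to give 2,4-dihydroxy-6-propylbenzoic acid F2, handled cold to avoid decarboxylation. Carboxylate-selective benzylation (BnBr, KHCO3, DMF, rt) brings the route back to 7.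

2. Step 8 (methylation beside the depside link). The hydrogen-bonded 2'-hydroxyl may react sluggishly, and longer exposure to base invites cleavage or intermolecular transfer of the ring-A acyl group. Fallback, setting out from 7, in which the methyl ether is installed before the depside bond exists: selective allylation of the free 4-hydroxyl (allyl bromide, K2CO3, acetone, rt) should give benzyl 2-hydroxy-6-propyl-4-(prop-2-en-1-yloxy)benzoate F3. Forcing methylation (MeI, K2CO3, DMF, 50 °C) should give benzyl 2-methoxy-6-propyl-4-(prop-2-en-1-yloxy)benzoate F4. Deallylation with the zerovalent palladium complex Pd(PPh3)4 and morpholine in THF should give benzyl 4-hydroxy-2-methoxy-6-propylbenzoate F5. Coupling of F5 with acid 13 under the conditions of step 7 (through mixed anhydride 14) rejoins the route at 16.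

3. Step 7 (depside coupling). Acyl transfer from the doubly ortho-substituted donor may be slow, and acylation may occur at the wrong hydroxyl, at both hydroxyls, or at ring carbon under the acidic conditions. Fallback, setting out from 13, which moves the activation from the acid side under acid to the phenol side under base: oxalyl chloride with catalytic DMF in CH2Cl2 should give 2-(benzyloxy)-4-methoxy-6-pentylbenzoyl chloride F6. F6 is then added to 7 in pyridine at 0 °C to rt, where the more acidic, unchelated 4'-hydroxyl should be acylated, and the route is rejoined at 15.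

**Further compounds**
F1 | step 2 | benzyl 3,5-dibromo-2,4-dihydroxy-6-propylbenzoate | CCCc1c(Br)c(O)c(Br)c(O)c1C(=O)OCc1ccccc1
F2 | step 2 | 2,4-dihydroxy-6-propylbenzoic acid | CCCc1cc(O)cc(O)c1C(=O)O
F3 | step 8 | benzyl 2-hydroxy-6-propyl-4-(prop-2-en-1-yloxy)benzoate | CCCc1cc(OCC=C)cc(O)c1C(=O)OCc1ccccc1
F4 | step 8 | benzyl 2-methoxy-6-propyl-4-(prop-2-en-1-yloxy)benzoate | CCCc1cc(OCC=C)cc(OC)c1C(=O)OCc1ccccc1
F5 | step 8 | benzyl 4-hydroxy-2-methoxy-6-propylbenzoate | CCCc1cc(O)cc(OC)c1C(=O)OCc1ccccc1
F6 | step 7 | 2-(benzyloxy)-4-methoxy-6-pentylbenzoyl chloride | CCCCCc1cc(OC)cc(OCc2ccccc2)c1C(Cl)=O
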